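**Retrosynthetic overview**

- The route rests on one feature of ring A: C8 carries the acyl carbon and its neighbour C8a carries the lactone oxygen O1. An aryne takes up exactly this ortho acyl/oxygen pair from a carboxylic acid, so the C8–C(=O) and C8a–O1 bonds are both cut back to a C8≡C8a aryne and 3-(4-methoxyphenyl)propanoic acid.
- The aryne precursor has SiMe3 on C8 and OTf on C8a. It is made from the 8-bromo-C8a-phenol by O-silylation, bromine–lithium exchange with retro-Brook shift, and triflation. This is used instead of a directed deprotonation, which the ester and the benzyl ethers would not tolerate.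
- The bromophenol comes from (S)-5,7-bis(benzyloxy)-4-phenylchroman-2-one by bromination at C8 and methanolysis. The lactone thereby tells C8a–O from C5–O and C8 from C6.
- C4 is set by rhodium-catalysed asymmetric phenyl addition to 5,7-bis(benzyloxy)coumarin, which comes from phloroglucinol and ethyl propiolate.
- Ring order: ring A is bought. The lactone ring is built in step 1, opened in step 5 and closed again in step 8 after the aryne step; hydrogenolysis ends the route.

Key step: step 7

Assumption: in step 3 the sense of induction is taken to follow that of simple coumarins, where the (S)-configured bisphosphine leads to the 4S lactone; should it be reversed, the antipodal ligand would be used.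

**Route**

Step 1
Reactants: 1 phloroglucinol; 2 ethyl propiolate
Product: 3 5,7-dihydroxycoumarin (5,7-dihydroxy-2H-chromen-2-one)
Conditions: ZnCl2 (1 equiv), dioxane, 90 °C
Reagents that add atoms: none
Why: Pechmann-type condensation, in which the Lewis acid promotes conjugate hydroarylation of the propiolate by the symmetric, electron-rich arene and the cis-cinnamate lactonises with loss of ethanol, the symmetry of 1 removing any question of regiochemistry.

Step 2
Reactants: 3 5,7-dihydroxycoumarin
Product: 4 5,7-bis(benzyloxy)coumarin
Conditions: BnBr (2.3 equiv), K2CO3, DMF, 50 °C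
Reagents that add atoms: benzyl bromide, BrCc1ccccc1
Why: Williamson ether synthesis on two acidic phenols; benzyl is chosen because it should survive every later step and is removed at the end by hydrogenolysis without touching the aryl methyl ether or the lactone.

Step 3
Reactants: 4 5,7-bis(benzyloxy)coumarin; 5 phenylboronic acid
Product: 6 (S)-5,7-bis(benzyloxy)-4-phenylchroman-2-one
Conditions: Rh(acac)(C2H4)2 (3 mol%), (S)-SEGPHOS (3.3 mol%), PhB(OH)2 (5 equiv), dioxane–H2O 10:1, 60 °C
Reagents that add atoms: none
Why: Hayashi–Miyaura asymmetric 1,4-addition, in which the phenyl complex of monovalent rhodium with the axially chiral bisphosphine inserts the C3=C4 bond on one face and hydrolysis of the rhodium enolate releases the lactone, so the ligand sets C4 as S.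

Step 4
Reactants: 6 (S)-5,7-bis(benzyloxy)-4-phenylchroman-2-one
Product: 7 (S)-5,7-bis(benzyloxy)-8-bromo-4-phenylchroman-2-one
Conditions: NBS (1.0 equiv), CH2Cl2, −20 → 0 °C, dark
Reagents that add atoms: N-bromosuccinimide, O=C1CCC(=O)N1Br
Why: Electrophilic aromatic bromination; C8 is ortho to the C7 and para to the C5 benzyloxy group, whereas C6 lies between the two ethers and has only the weakly donating acyloxy oxygen para to it, so the halogen should enter at C8, as resorcinol diethers react at the ortho/para carbon and not between the oxygens.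

Step 5
Reactants: 7 (S)-5,7-bis(benzyloxy)-8-bromo-4-phenylchroman-2-one
Product: 8 methyl (S)-3-[4,6-bis(benzyloxy)-3-bromo-2-hydroxyphenyl]-3-phenylpropanoate
Conditions: NaOMe (1.1 equiv), MeOH–THF, 0 °C; then AcOH (1.1 equiv), cold work-up
Reagents that add atoms: sodium methoxide, [Na+].[O-]C; methanol, CO
Why: Transesterification (lactone methanolysis), in which methoxide opens the aryl ester to the more stable methyl ester and the 2-bromophenoxide; cold neutralisation should give the hydroxy ester, which is carried on at once to forestall relactonisation.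

Step 6
Reactants: 8 methyl (S)-3-[4,6-bis(benzyloxy)-3-bromo-2-hydroxyphenyl]-3-phenylpropanoate
Product: 11 methyl (S)-3-[2,4-bis(benzyloxy)-6-(trifluoromethylsulfonyloxy)-5-(trimethylsilyl)phenyl]-3-phenylpropanoate, via aryl trimethylsilyl ether 9 (not isolated), via lithium 2-silylphenoxide 10 (not isolated)
Conditions: HMDS, THF, 65 °C, then volatiles removed; n-BuLi (1.05 equiv), THF–Et2O, −100 °C; then Tf2O, −100 → −78 °C
Reagents that add atoms: hexamethyldisilazane, C[Si](C)(C)N[Si](C)(C)C; triflic anhydride, O=S(=O)(OS(=O)(=O)C(F)(F)F)C(F)(F)F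
Why: O-silylation followed by Parham-type bromine–lithium exchange at −100 °C, which is faster than addition of butyllithium to the ester, gives the C8 aryllithium; this undergoes the 1,3 retro-Brook shift of silicon from oxygen to carbon, and the phenoxide set free is triflated in the same flask.

Step 7
Reactants: 11 methyl (S)-3-[2,4-bis(benzyloxy)-6-(trifluoromethylsulfonyloxy)-5-(trimethylsilyl)phenyl]-3-phenylpropanoate; 12 3-(4-methoxyphenyl)propanoic acid
Product: 14 methyl (S)-3-{4,6-bis(benzyloxy)-2-hydroxy-3-[3-(4-methoxyphenyl)propanoyl]phenyl}-3-phenylpropanoate, via aryne 13 (not isolated)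
Conditions: CsF (4 equiv), 12 (1.2 equiv), anhydrous THF, sealed tube, 125 °C
Reagents that add atoms: none
Why: Fluoride removes the C8 silyl group and the C8a triflate departs to give aryne 13; the caesium carboxylate of 12 adds through oxygen to C8a, the aryl anion left on C8 attacks the carbonyl of the aryl ester just formed, and the four-membered alkoxide opens to the ortho-acyl phenoxide, so that C8a–O and C8–C(=O) are made in one operation. This is the known insertion of arynes into the C–O bond of carboxylic acids, in effect an anionic Fries-type 1,3 acyl shift triggered by addition to the aryne. No ring is closed and no stereocentre is formed; C4 is not enolisable and is not touched. The step needs oxygen to add at C8a and not at C8: the C7 benzyloxy group beside the triple bond withdraws σ-density, bends the aryne so that C8a is the more linear and more electrophilic carbon, and stabilises the charge developing on C8, a bias expected to override the steric shielding of C8a by the branched C4 substituent. It also needs acyl transfer to beat protonation of the C8 anion, which dry THF at high temperature and only a small excess of the acid as the sole proton source should favour. Because O5 stays benzylated, the new C8a hydroxyl is the only phenol that can later close the lactone, so the 8-acyl and not the 6-acyl chromanone will result.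

Step 8
Reactants: 14 methyl (S)-3-{4,6-bis(benzyloxy)-2-hydroxy-3-[3-(4-methoxyphenyl)propanoyl]phenyl}-3-phenylpropanoate
Product: 15 (S)-5,7-bis(benzyloxy)-8-[3-(4-methoxyphenyl)propanoyl]-4-phenylchroman-2-one
Conditions: p-TsOH·H2O (10 mol%), toluene, 80 °C
Reagents that add atoms: none
Why: Acid-catalysed intramolecular transesterification (lactonisation) of the only free phenol onto the methyl ester with loss of methanol, under conditions mild enough to leave the benzyl ethers and the C4 centre alone.

Step 9
Reactants: 15 (S)-5,7-bis(benzyloxy)-8-[3-(4-methoxyphenyl)propanoyl]-4-phenylchroman-2-one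
Product: 16 (S)-5,7-dihydroxy-8-[3-(4-methoxyphenyl)propanoyl]-4-phenylchroman-2-one (target)
Conditions: H2 (1 atm), Pd/C (10%), EtOAc, rt
Reagents that add atoms: none
Why: Catalytic hydrogenolysis of the two aryl benzyl ethers under neutral, aprotic conditions; the hindered, hydrogen-bonded acylphloroglucinol ketone, the lactone and the aryl methyl ether should be inert, and neutral conditions avoid translactonisation onto the freed C5 hydroxyl.

**Compound list**

1 | phloroglucinol | Oc1cc(O)cc(O)c1 | starting material
2 | ethyl propiolate | C#CC(=O)OCC | starting material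
3 | 5,7-dihydroxycoumarin | O=C1C=Cc2c(O)cc(O)cc2O1 | intermediate
4 | 5,7-bis(benzyloxy)coumarin | O=C1C=Cc2c(OCc3ccccc3)cc(OCc3ccccc3)cc2O1 | intermediate
5 | phenylboronic acid | OB(O)c1ccccc1 | starting material
6 | (S)-5,7-bis(benzyloxy)-4-phenylchroman-2-one | O=C1C[C@@H](c2ccccc2)c2c(OCc3ccccc3)cc(OCc3ccccc3)cc2O1 | intermediate
7 | (S)-5,7-bis(benzyloxy)-8-bromo-4-phenylchroman-2-one | O=C1C[C@@H](c2ccccc2)c2c(OCc3ccccc3)cc(OCc3ccccc3)c(Br)c2O1 | intermediate
8 | methyl (S)-3-[4,6-bis(benzyloxy)-3-bromo-2-hydroxyphenyl]-3-phenylpropanoate | COC(=O)C[C@@H](c1ccccc1)c1c(OCc2ccccc2)cc(OCc2ccccc2)c(Br)c1O | intermediate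
9 | methyl (S)-3-[4,6-bis(benzyloxy)-3-bromo-2-(trimethylsilyloxy)phenyl]-3-phenylpropanoate (not isolated) | COC(=O)C[C@@H](c1ccccc1)c1c(OCc2ccccc2)cc(OCc2ccccc2)c(Br)c1O[Si](C)(C)C | intermediate
10 | lithium 3,5-bis(benzyloxy)-2-[(S)-3-methoxy-3-oxo-1-phenylpropyl]-6-(trimethylsilyl)phenoxide (not isolated) | COC(=O)C[C@@H](c1ccccc1)c1c(OCc2ccccc2)cc(OCc2ccccc2)c([Si](C)(C)C)c1[O-].[Li+] | intermediate
11 | methyl (S)-3-[2,4-bis(benzyloxy)-6-(trifluoromethylsulfonyloxy)-5-(trimethylsilyl)phenyl]-3-phenylpropanoate | COC(=O)C[C@@H](c1ccccc1)c1c(OCc2ccccc2)cc(OCc2ccccc2)c([Si](C)(C)C)c1OS(=O)(=O)C(F)(F)F | intermediate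
12 | 3-(4-methoxyphenyl)propanoic acid | COc1ccc(CCC(=O)O)cc1 | starting material
13 | methyl (S)-3-[4,6-bis(benzyloxy)-2,3-didehydrophenyl]-3-phenylpropanoate (aryne, C8≡C8a; not isolated) | COC(=O)C[C@@H](c1ccccc1)C1=C(OCc2ccccc2)C=C(OCc2ccccc2)C#C1 | intermediate
14 | methyl (S)-3-{4,6-bis(benzyloxy)-2-hydroxy-3-[3-(4-methoxyphenyl)propanoyl]phenyl}-3-phenylpropanoate | COC(=O)C[C@@H](c1ccccc1)c1c(OCc2ccccc2)cc(OCc2ccccc2)c(C(=O)CCc2ccc(OC)cc2)c1O | intermediate
15 | (S)-5,7-bis(benzyloxy)-8-[3-(4-methoxyphenyl)propanoyl]-4-phenylchroman-2-one | COc1ccc(CCC(=O)c2c(OCc4ccccc4)cc(OCc5ccccc5)c3c2OC(=O)C[C@H]3c2ccccc2)cc1 | intermediate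
16 | (S)-5,7-dihydroxy-8-[3-(4-methoxyphenyl)propanoyl]-4-phenylchroman-2-one | COc1ccc(CCC(=O)c2c(O)cc(O)c3c2OC(=O)C[C@H]3c2ccccc2)cc1 | target

**Step count and risks**

Total step count: 9. Longest linear sequence: 9 steps (from phloroglucinol).

The three steps most likely to fail are steps 7, 6 and 3, in that order.

First, step 7. Several things may go wrong here:
- The C8 aryl anion may be protonated before it transfers the acyl group, which would leave the simple aryl ester.
- The carboxylate may add at C8 instead of C8a under steric pressure from the C4 branch.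
- The side-chain ester carbonyl may intercept the aryne, or a benzylic C–H of the C7 ether may quench the anion.
- The product phenoxide may partly lactonise in the flask; this is harmless, since step 8 converges on the same lactone.

The fallback sets out from 8 and returns at 14, and generates the same aryl anion/aryl ester pair without an aryne. Phenol 8 would be esterified with acid 12 (EDC·HCl, DMAP, CH2Cl2) to give the bromoaryl ester methyl (S)-3-{4,6-bis(benzyloxy)-3-bromo-2-[3-(4-methoxyphenyl)propanoyloxy]phenyl}-3-phenylpropanoate F1. Bromine–lithium exchange (n-BuLi, THF, −100 °C) would then place the carbanion on C8 with no ambiguity of position. The known anionic Fries rearrangement (1,3 shift of the acyl group from oxygen to carbon) should give 14 after work-up.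

Second, step 6. Butyllithium may add to the methyl ester or deprotonate next to it in competition with the exchange, and the aryllithium may be protonated before silicon migrates. The fallback sets out from 7 and returns at 11, and keeps the ester out of the flask while the organolithium is used:
- Lactone 7 would be reduced with LiBH4 (THF, 0 °C → rt) to the diol (S)-3-[4,6-bis(benzyloxy)-3-bromo-2-hydroxyphenyl]-3-phenylpropan-1-ol F2.
- HMDS would give the bis(trimethylsilyl) ether F3.
- n-BuLi (THF, −78 °C) and then PhNTf2 would effect exchange, retro-Brook shift of the aryl silyl group only and triflation, giving the silyl triflate primary trimethylsilyl ether F4.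
- Work-up with dilute citric acid would remove that ether to give the primary alcohol F5.
- Oxidation with TEMPO/PhI(OAc)2 in MeCN–H2O would give the carboxylic acid F6.
- Esterification with trimethylsilyldiazomethane (MeOH–toluene) would return 11.

Third, step 3. The C5 benzyloxy group peri to C4 may slow insertion of the aryl–rhodium species so much that protodeboronation of the boronic acid wins, or it may erode facial selectivity. The fallback sets out from 1 and returns at 6; the phenyl group is built in first and the small nucleophile, hydride, is delivered asymmetrically: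
- Pechmann condensation of 1 with ethyl benzoylacetate (H2SO4 or CF3CO2H) would give 5,7-dihydroxy-4-phenylcoumarin F7.
- Benzylation (BnBr, K2CO3, DMF) would give 5,7-bis(benzyloxy)-4-phenylcoumarin F8.
- Copper hydride asymmetric conjugate reduction (Cu(OAc)2·H2O, DTBM-SEGPHOS of the appropriate hand, diethoxymethylsilane, t-BuOH, toluene) should give 6.

**Further compounds**

F1 | step 7 | methyl (S)-3-{4,6-bis(benzyloxy)-3-bromo-2-[3-(4-methoxyphenyl)propanoyloxy]phenyl}-3-phenylpropanoate | COC(=O)C[C@@H](c1ccccc1)c1c(OCc2ccccc2)cc(OCc2ccccc2)c(Br)c1OC(=O)CCc1ccc(OC)cc1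
F2 | step 6 | (S)-3-[4,6-bis(benzyloxy)-3-bromo-2-hydroxyphenyl]-3-phenylpropan-1-ol | OCC[C@@H](c1ccccc1)c1c(OCc2ccccc2)cc(OCc2ccccc2)c(Br)c1O
F3 | step 6 | (S)-{3-[4,6-bis(benzyloxy)-3-bromo-2-(trimethylsilyloxy)phenyl]-3-phenylpropoxy}trimethylsilane | C[Si](C)(C)OCC[C@@H](c1ccccc1)c1c(OCc2ccccc2)cc(OCc2ccccc2)c(Br)c1O[Si](C)(C)C
F4 | step 6 | (S)-3,5-bis(benzyloxy)-2-[1-phenyl-3-(trimethylsilyloxy)propyl]-6-(trimethylsilyl)phenyl trifluoromethanesulfonate | C[Si](C)(C)OCC[C@@H](c1ccccc1)c1c(OCc2ccccc2)cc(OCc2ccccc2)c([Si](C)(C)C)c1OS(=O)(=O)C(F)(F)F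
F5 | step 6 | (S)-3,5-bis(benzyloxy)-2-(3-hydroxy-1-phenylpropyl)-6-(trimethylsilyl)phenyl trifluoromethanesulfonate | OCC[C@@H](c1ccccc1)c1c(OCc2ccccc2)cc(OCc2ccccc2)c([Si](C)(C)C)c1OS(=O)(=O)C(F)(F)F
F6 | step 6 | (S)-3-[2,4-bis(benzyloxy)-6-(trifluoromethylsulfonyloxy)-5-(trimethylsilyl)phenyl]-3-phenylpropanoic acid | OC(=O)C[C@@H](c1ccccc1)c1c(OCc2ccccc2)cc(OCc2ccccc2)c([Si](C)(C)C)c1OS(=O)(=O)C(F)(F)F
F7 | step 3 | 5,7-dihydroxy-4-phenylcoumarin | O=C1C=C(c2ccccc2)c2c(O)cc(O)cc2O1
F8 | step 3 | 5,7-bis(benzyloxy)-4-phenylcoumarin | O=C1C=C(c2ccccc2)c2c(OCc3ccccc3)cc(OCc3ccccc3)cc2O1
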